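**Retrosynthetic overview** (drimane numbering: ring carbons C1–C10, C11 = the CH2O carbon on C9)
- Last bond: the C11–O aryl ether, by Mitsunobu coupling of commercial isofraxidin with 3β-hydroxydrimenol.
- 3β-Hydroxydrimenol comes from a ring-A enone (reductive methylation gives the C4 gem-dimethyl group and the trans hydrogen at C5, hydride sets C3). That enone comes from a bicyclic dienedione whose C9 carbonyl is turned into CH–CH2OH by methylenation and face-selective hydroboration.
- Key disconnection: ring B of the dienedione is opened at C5–C6 and C7=C8, which leaves a monocyclic vinylogous ester and a two-carbon acetaldehyde unit (an acetal Grignard reagent). Forward, this is a Stork–Danheiser addition/transposition followed by aldol condensation in one flask.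
- Enabling feature: in ring A of the precursor, C5 is the carbonyl carbon of the vinylogous ester O–C3=C4–C5=O and sits next to quaternary C10. The propanoyl group on C10 (C9=O) has a single enolisable carbon, C8. The C6–C7 unit can therefore only bridge C5 and C8, closing the six-membered ring B (C5–C6–C7–C8–C9–C10).
- Ring order: ring A first (asymmetric Michael addition sets C10, then Dieckmann closure), ring B in the key step, the coumarin last.

Key step: step 4

Remark: of the two pseudoenantiomeric cinchona catalysts, the one that delivers the (R)-configured Michael adduct is taken; the sense of induction is assumed, not known.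

**Step 1**
Reactants: 1 methyl 2-methyl-3-oxopentanoate (racemic); 2 pent-1-en-3-one
Product: 3 methyl (2R)-2-methyl-5-oxo-2-propanoylheptanoate
Conditions: 9-O-(9-phenanthryl)cupreidine-type bifunctional cinchona catalyst (10 mol %), CH2Cl2, −20 °C
Reagents that add atoms: none
Why: Organocatalytic asymmetric Michael addition; the catalyst deprotonates the β-keto ester and guides the enone to one face of the enolate, which should set the quaternary centre C10.

**Step 2**
Reactants: 3 methyl (2R)-2-methyl-5-oxo-2-propanoylheptanoate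
Product: 4 (4R)-2,4-dimethyl-4-propanoylcyclohexane-1,3-dione
Conditions: KOtBu (2.2 equiv), THF, −20 → 0 °C; then 1 M HCl
Reagents that add atoms: none
Why: Dieckmann-type intramolecular Claisen condensation (6-exo-trig): the C4 enolate of the side-chain ethyl ketone acylates at the ester carbon C5, and irreversible deprotonation of the β-diketone should drain the reversible aldol adducts; C10 is quaternary and cannot epimerise.

**Step 3**
Reactants: 4 (4R)-2,4-dimethyl-4-propanoylcyclohexane-1,3-dione
Product: 5 (6R)-3-ethoxy-2,6-dimethyl-6-propanoylcyclohex-2-en-1-one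
Conditions: EtOH, TsOH·H2O (5 mol %), PhH, reflux, Dean–Stark
Reagents that add atoms: ethanol, CCO
Why: Acid-catalysed enol etherification under thermodynamic control should put the ethoxy group on the less hindered oxygen (C3) and leave the carbonyl next to the quaternary carbon (C5), giving the vinylogous ester.

**Step 4**
Reactants: 5 (6R)-3-ethoxy-2,6-dimethyl-6-propanoylcyclohex-2-en-1-one; 6 (1,3-dioxolan-2-ylmethyl)magnesium bromide
Product: 10 (8aS)-2,5,8a-trimethyl-4,7,8,8a-tetrahydronaphthalene-1,6-dione, via lithium enolate 7 (not isolated), via tertiary carbinol 8 (not isolated), via keto aldehyde 9 (not isolated)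
Conditions: LiN(SiMe3)2 (1.05 equiv), THF, −78 °C; CeCl3 (1.5 equiv), 6 (2 equiv), −78 → 0 °C; then 3 M HCl, THF, 50 °C
Reagents that add atoms: water, O
Why: Lithium enolate 7 masks the only other electrophile (the C9 ketone, through its single enolisable carbon C8), so the cerium-activated Grignard reagent adds 1,2 to the vinylogous-ester carbonyl C5 and forms C5–C6; on acidification carbinol 8 undergoes the Stork–Danheiser carbonyl transposition (loss of water and ethanol) to the C3 enone, and the dioxolane is hydrolysed to aldehyde 9. The C9 ketone then enolises toward C8 (C10 is quaternary) and condenses with the aldehyde carbon C7 in an acid-catalysed intramolecular aldol condensation, which forms C7=C8 and closes ring B. The closest known reaction type is a Stork–Danheiser addition to a 3-alkoxy-enone followed by aldol cyclodehydration of the unmasked oxoalkyl side chain, a Robinson-type annulation with an acetaldehyde unit. Ring B closes in the 6-(enolendo)-exo-trig mode; ring A is already present. No stereocentre is created: C5 becomes sp2 (the carbinol centre of 8 is lost) and the non-enolisable quaternary C10 is carried through unchanged. The step needs addition at C5 and not at C9, secured by the enolate masking, and aldolisation between C8 and C7 and not bridged closures from C2 or onto C3, which would give Bredt-strained bicyclo[2.2.2]octenes and are reversible dead ends.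

**Step 5**
Reactants: 10 (8aS)-2,5,8a-trimethyl-4,7,8,8a-tetrahydronaphthalene-1,6-dione
Product: 11 (8aS)-6,6-(ethylenedioxy)-2,5,8a-trimethyl-4,6,7,8-tetrahydronaphthalen-1(8aH)-one
Conditions: TMSOCH2CH2OTMS (1.3 equiv), TMSOTf (5 mol %), CH2Cl2, −78 → −20 °C
Reagents that add atoms: 1,2-bis(trimethylsilyloxy)ethane, C[Si](C)(C)OCCO[Si](C)(C)C
Why: Aprotic silyl-triflate-catalysed ketalisation; the C3 carbonyl (flanked by CH2) should react while the C9 carbonyl next to quaternary C10 does not, and the low temperature should prevent migration of the C4=C5 double bond.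

**Step 6**
Reactants: 11 (8aS)-6,6-(ethylenedioxy)-2,5,8a-trimethyl-4,6,7,8-tetrahydronaphthalen-1(8aH)-one
Product: 12 (8aR)-6,6-(ethylenedioxy)-2,5,8a-trimethyl-1-methylidene-1,4,6,7,8,8a-hexahydronaphthalene
Conditions: Cp2TiMe2 (2.5 equiv), PhMe/THF, 70 °C
Reagents that add atoms: dimethyltitanocene Cp2TiMe2, [CH3-].[CH3-].[cH-]1cccc1.[cH-]1cccc1.[Ti+4]
Why: Carbonyl methylenation by the titanium methylidene formed on heating; the reagent is non-basic, so the doubly allylic C6 hydrogens should be left alone (the descriptor at C10 changes only because the priorities change).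

**Step 7**
Reactants: 12 (8aR)-6,6-(ethylenedioxy)-2,5,8a-trimethyl-1-methylidene-1,4,6,7,8,8a-hexahydronaphthalene
Product: 15 (4aR,5S)-5-(hydroxymethyl)-1,4a,6-trimethyl-4,4a,5,8-tetrahydronaphthalen-2(3H)-one, via alkylborane 13 (not isolated), via ketal alcohol 14 (not isolated)
Conditions: 9-BBN (2 equiv), THF, 0 → 50 °C; NaOH, H2O2, 0 °C → rt; then 1 M HCl, THF, rt
Reagents that add atoms: hydrogen peroxide, OO; water, O
Why: Hydroboration–oxidation; 9-BBN should place boron on the terminal carbon C11 of the 1,1-disubstituted alkene and deliver hydrogen to C9 from the face opposite the C10 methyl group, which sets C9, and the acid then hydrolyses the ketal back to the ring-A enone.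

**Step 8**
Reactants: 15 (4aR,5S)-5-(hydroxymethyl)-1,4a,6-trimethyl-4,4a,5,8-tetrahydronaphthalen-2(3H)-one
Product: 17 (4aS,5S,8aR)-5-(hydroxymethyl)-1,1,4a,6-tetramethyl-3,4,4a,5,8,8a-hexahydronaphthalen-2(1H)-one, via dilithium enolate alkoxide 16 (not isolated)
Conditions: Li (2.2 equiv), NH3(l)/THF, −78 °C; MeI (5 equiv), −78 → −33 °C; NH4Cl
Reagents that add atoms: iodomethane, CI
Why: Dissolving-metal (Birch-type) reductive alkylation of the enone; the β-carbanion at C5 should be protonated axially, anti to the C10 methyl group (trans ring fusion, the hydroxyl supplying the proton), and the regiospecific C3–C4 enolate 16 is C-methylated to the gem-dimethyl group.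

**Step 9**
Reactants: 17 (4aS,5S,8aR)-5-(hydroxymethyl)-1,1,4a,6-tetramethyl-3,4,4a,5,8,8a-hexahydronaphthalen-2(1H)-one
Product: 18 (2S,4aS,5S,8aR)-5-(hydroxymethyl)-1,1,4a,6-tetramethyl-1,2,3,4,4a,5,8,8a-octahydronaphthalen-2-ol
Conditions: NaBH4, MeOH, 0 °C
Reagents that add atoms: none
Why: Borohydride reduction; hydride should attack the 4,4-dimethyl ketone axially from the α-face and give the equatorial 3β-alcohol (3S).

**Step 10**
Reactants: 18 (2S,4aS,5S,8aR)-5-(hydroxymethyl)-1,1,4a,6-tetramethyl-1,2,3,4,4a,5,8,8a-octahydronaphthalen-2-ol; 19 isofraxidin (7-hydroxy-6,8-dimethoxy-2H-chromen-2-one)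
Product: 20 7-{[(1S,4aR,6S,8aS)-6-hydroxy-2,5,5,8a-tetramethyl-1,4,4a,5,6,7,8,8a-octahydronaphthalen-1-yl]methoxy}-6,8-dimethoxy-2H-chromen-2-one
Conditions: PPh3, DIAD, THF, 0 °C → rt
Reagents that add atoms: none
Why: Mitsunobu etherification; only the primary C11 hydroxyl should be activated (the neopentyl secondary C3 hydroxyl is inert), and the phenol of 19 displaces the oxyphosphonium group at a non-stereogenic carbon.

**Compound list**
1 | methyl 2-methyl-3-oxopentanoate (racemic) | CCC(=O)C(C)C(=O)OC | starting material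
2 | pent-1-en-3-one | C=CC(=O)CC | starting material
3 | methyl (2R)-2-methyl-5-oxo-2-propanoylheptanoate | CCC(=O)CC[C@@](C(=O)OC)(C(=O)CC)C | intermediate
4 | (4R)-2,4-dimethyl-4-propanoylcyclohexane-1,3-dione (C2 epimers and enol forms) | O=C1C(C)C(=O)CC[C@@]1(C(=O)CC)C | intermediate
5 | (6R)-3-ethoxy-2,6-dimethyl-6-propanoylcyclohex-2-en-1-one | O=C1C(C)=C(OCC)CC[C@@]1(C(=O)CC)C | intermediate
6 | (1,3-dioxolan-2-ylmethyl)magnesium bromide | Br[Mg]CC1OCCO1 | starting material
7 | lithium enolate of 5 at the propanoyl group (C8=C9–OLi) | O=C1C(C)=C(OCC)CC[C@@]1(C([O-])=CC)C.[Li+] | intermediate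
8 | (6S)-1-(1,3-dioxolan-2-ylmethyl)-3-ethoxy-2,6-dimethyl-6-propanoylcyclohex-2-en-1-ol (C1 epimers) | OC1(CC2OCCO2)C(C)=C(OCC)CC[C@@]1(C(=O)CC)C | intermediate
9 | 2-[(6S)-2,6-dimethyl-3-oxo-6-propanoylcyclohex-1-en-1-yl]acetaldehyde | O=CCC1=C(C)C(=O)CC[C@@]1(C(=O)CC)C | intermediate
10 | (8aS)-2,5,8a-trimethyl-4,7,8,8a-tetrahydronaphthalene-1,6-dione | O=C1C(C)=CCC2=C(C)C(=O)CC[C@]12C | intermediate
11 | (8aS)-6,6-(ethylenedioxy)-2,5,8a-trimethyl-4,6,7,8-tetrahydronaphthalen-1(8aH)-one | O=C1C(C)=CCC2=C(C)C3(OCCO3)CC[C@]12C | intermediate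
12 | (8aR)-6,6-(ethylenedioxy)-2,5,8a-trimethyl-1-methylidene-1,4,6,7,8,8a-hexahydronaphthalene | C=C1C(C)=CCC2=C(C)C3(OCCO3)CC[C@]12C | intermediate
13 | B-alkyl-9-borabicyclo[3.3.1]nonane adduct of 12 (boron on C11, hydrogen on C9 anti to the C10 methyl group) | C1CC2CCCC(C1)B2C[C@H]1C(C)=CCC2=C(C)C3(OCCO3)CC[C@]12C | intermediate
14 | [(1S,8aR)-6,6-(ethylenedioxy)-2,5,8a-trimethyl-1,4,6,7,8,8a-hexahydronaphthalen-1-yl]methanol | OC[C@H]1C(C)=CCC2=C(C)C3(OCCO3)CC[C@]12C | intermediate
15 | (4aR,5S)-5-(hydroxymethyl)-1,4a,6-trimethyl-4,4a,5,8-tetrahydronaphthalen-2(3H)-one | OC[C@H]1C(C)=CCC2=C(C)C(=O)CC[C@]12C | intermediate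
16 | dilithium C3–C4 enolate / C11 alkoxide of the reduced enone (trans-fused, hydrogen at C5 anti to the C10 methyl group) | [Li+].[Li+].[O-]C[C@H]1C(C)=CC[C@H]2C(C)=C([O-])CC[C@]12C | intermediate
17 | (4aS,5S,8aR)-5-(hydroxymethyl)-1,1,4a,6-tetramethyl-3,4,4a,5,8,8a-hexahydronaphthalen-2(1H)-one | OC[C@H]1C(C)=CC[C@H]2C(C)(C)C(=O)CC[C@]12C | intermediate
18 | (2S,4aS,5S,8aR)-5-(hydroxymethyl)-1,1,4a,6-tetramethyl-1,2,3,4,4a,5,8,8a-octahydronaphthalen-2-ol (3β-hydroxydrimenol) | OC[C@H]1C(C)=CC[C@H]2C(C)(C)[C@@H](O)CC[C@]12C | intermediate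
19 | isofraxidin (7-hydroxy-6,8-dimethoxy-2H-chromen-2-one) | COc1cc2ccc(=O)oc2c(OC)c1O | starting material
20 | 7-{[(1S,4aR,6S,8aS)-6-hydroxy-2,5,5,8a-tetramethyl-1,4,4a,5,6,7,8,8a-octahydronaphthalen-1-yl]methoxy}-6,8-dimethoxy-2H-chromen-2-one | COc1cc2ccc(=O)oc2c(OC)c1OC[C@H]1C(C)=CC[C@H]2C(C)(C)[C@@H](O)CC[C@]12C | target

Total step count: 10. Longest linear sequence: 10 steps (1 and 2 to 20; 6 and 19 are bought).

**Steps most likely to fail**

1. Step 4 (key step). What may go wrong: the 1,2-addition to the hindered vinylogous-ester carbonyl (between quaternary C10 and the methyl-bearing C4) may stay incomplete, the β-alkoxy Grignard reagent may eliminate before it adds, or the C9 ketone may be attacked if the enolate masking is incomplete. Fallback, from 5 back to 10: 5 is enolised as in step 4 and treated with allylmagnesium bromide, which adds to hindered carbonyls through a cyclic transition state, to give the carbinol (6S)-3-ethoxy-2,6-dimethyl-1-(prop-2-en-1-yl)-6-propanoylcyclohex-2-en-1-ol F1. Dilute HCl converts it into the transposed enone (4S)-2,4-dimethyl-3-(prop-2-en-1-yl)-4-propanoylcyclohex-2-en-1-one F2. Lemieux–Johnson cleavage of the terminal alkene (OsO4 cat., NaIO4, 2,6-lutidine) gives keto aldehyde 9, which is then isolated and closed to 10 with TsOH in warm toluene.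

2. Step 2. What may go wrong: aldol condensation (C4 enolate onto the C9 ketone, or C8 enolate onto the C3 ketone) may outrun acylation at the hindered ester, or the β-keto ester may suffer retro-Claisen cleavage. Fallback, from 2 back to 4: pentan-3-one is formylated (HCO2Et, NaH) to 2-methyl-3-oxopentanal F3. The cinchona-catalysed Michael addition of F3 to 2 gives (2S)-2-methyl-5-oxo-2-propanoylheptanal F4. A mild amine-mediated aldol addition, in which the aldehyde is the only good acceptor, gives the ketol (4S)-3-hydroxy-2,4-dimethyl-4-propanoylcyclohexan-1-one F5, and oxidation with 2-iodoxybenzoic acid gives 4.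

3. Step 1. What may go wrong: facial discrimination may be poor for an acyclic β-keto ester whose two carbonyl arms are of similar size, giving low enantiomeric purity at C10. Fallback, from 1 back to 3: 1 is condensed with L-valine diethylamide (TsOH cat.) to the enamino ester methyl (2Z)-3-{[(2S)-1-(diethylamino)-3-methyl-1-oxobutan-2-yl]amino}-2-methylpent-2-enoate F6. Cu(OAc)2·H2O-catalysed Michael addition to 2 gives the α-quaternary imine methyl (2R)-2-{N-[(2S)-1-(diethylamino)-3-methyl-1-oxobutan-2-yl]propanimidoyl}-2-methyl-5-oxoheptanoate F7, and aqueous HCl releases 3 and the auxiliary. The D-configured auxiliary is taken if the sense of induction requires it.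

**Further compounds**
F1 | step 4 | (6S)-3-ethoxy-2,6-dimethyl-1-(prop-2-en-1-yl)-6-propanoylcyclohex-2-en-1-ol (C1 epimers) | OC1(CC=C)C(C)=C(OCC)CC[C@@]1(C(=O)CC)C
F2 | step 4 | (4S)-2,4-dimethyl-3-(prop-2-en-1-yl)-4-propanoylcyclohex-2-en-1-one | C=CCC1=C(C)C(=O)CC[C@@]1(C(=O)CC)C
F3 | step 2 | 2-methyl-3-oxopentanal | CCC(=O)C(C)C=O
F4 | step 2 | (2S)-2-methyl-5-oxo-2-propanoylheptanal | CCC(=O)CC[C@@](C=O)(C(=O)CC)C
F5 | step 2 | (4S)-3-hydroxy-2,4-dimethyl-4-propanoylcyclohexan-1-one (C2 and C3 epimers) | OC1C(C)C(=O)CC[C@@]1(C(=O)CC)C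
F6 | step 1 | methyl (2Z)-3-{[(2S)-1-(diethylamino)-3-methyl-1-oxobutan-2-yl]amino}-2-methylpent-2-enoate | CC/C(N[C@@H](C(C)C)C(=O)N(CC)CC)=C(\C)C(=O)OC
F7 | step 1 | methyl (2R)-2-{N-[(2S)-1-(diethylamino)-3-methyl-1-oxobutan-2-yl]propanimidoyl}-2-methyl-5-oxoheptanoate | CCC(=O)CC[C@@](C(=O)OC)(C(CC)=N[C@@H](C(C)C)C(=O)N(CC)CC)C
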